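**Plan**

1. Retrosynthesis: the C3–O bond, the O5 acetal and the O7–prenyl bond are cut first, which leads back to acacetin. Ring C of acacetin (the pyranone; ring A is the benzo ring, ring B the anisyl ring, flavone numbering) is then cut at C4a–C4, C4–C3 and O1–C2 into an aryl iodide, CO and 4-ethynylanisole.
2. Enabling feature: C4 is an isolated carbonyl carbon between C4a and C3, so CO can supply it. C4a is flanked by O1 and O5, which are equivalent in 2-iodophloroglucinol triacetate, so either oxygen may close ring C and the other becomes the C5 hydroxyl.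
3. Forward: phloroglucinol is iodinated and acetylated, and a palladium-catalysed carbonylative alkyne annulation then builds ring C, the only ring formed (rings A and B are bought), to give acacetin.
4. The route is completed by 7-O-prenylation, 5-O-methoxymethylation, C3 lithiation–borylation–oxidation and mild acid release of the 5-hydroxyl. The prenyl ether is attached only after the palladium step, because aryl allyl-type ethers can be ionised by zerovalent palladium in the presence of secondary amines.
5. Stereochemistry: the target has no stereocentre and the prenyl alkene carries two identical methyl groups, so nothing needs to be controlled.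

Key step: step 3

Remark: diethylamine is expected to remove all three acetates during the annulation, so the product of that step is written as the free diphenol acacetin.

**Route**

Step 1
Reactants: 1 phloroglucinol (benzene-1,3,5-triol)
Product: 2 2-iodobenzene-1,3,5-triol
Conditions: I2 (1.0 equiv), NaHCO3 (1.1 equiv), THF/H2O (1:1), 0 °C to rt; crude product used at once
Reagents that add atoms: iodine, II
Why: Electrophilic aromatic iodination of the strongly activated triol under bicarbonate buffering should stop at the mono-iodide with one equivalent of iodine at low temperature, and all three ring positions are equivalent, so no regiochemical question arises.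

Step 2
Reactants: 2 2-iodobenzene-1,3,5-triol
Product: 3 2-iodobenzene-1,3,5-triyl triacetate
Conditions: Ac2O (4 equiv), pyridine, DMAP (cat.), CH2Cl2, 0 °C to rt
Reagents that add atoms: acetic anhydride, CC(=O)OC(C)=O
Why: Pyridine-mediated O-acetylation (nucleophilic acyl substitution) should turn the air-sensitive iodotriol into a stable, purifiable triacetate, which is the substrate class used for carbonylative flavone annulation and is less prone to loss of iodine.

Step 3
Reactants: 3 2-iodobenzene-1,3,5-triyl triacetate; 4 carbon monoxide; 5 4-ethynylanisole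
Product: 8 acacetin (5,7-dihydroxy-2-(4-methoxyphenyl)-4H-chromen-4-one), via triacetoxyaryl ynone 6 (not isolated), via diethylamino enone 7 (not isolated)
Conditions: PdCl2(PPh3)2 (5 mol %), Ph2P(CH2)3PPh2 (5 mol %), thiourea (5 mol %), DBU (2 equiv), Et2NH, CO (1 atm), 40–50 °C; aq. NH4Cl work-up
Reagents that add atoms: none
Why: The divalent precatalyst PdCl2(PPh3)2 is reduced in the flask to zerovalent palladium, which adds oxidatively to the aryl iodide of 3; migratory insertion of CO gives an aroylpalladium iodide that is alkynylated by 5 (amine base, no copper) and reductively eliminates ynone 6, so that C4a–C4 and C4–C3 are formed in a carbonylative Sonogashira coupling. Diethylamine then cleaves the aryl acetates and adds to the ynone to give enaminone 7, and one of the two equivalent ortho phenoxides displaces the amine at C2 by addition–elimination, which closes ring C through O1–C2 in what amounts to a 6-endo closure. The closest known reaction type is the palladium-catalysed carbonylative annulation of 2-iodophenyl acetates with terminal alkynes to flavones. No stereocentre is formed. The step needs CO insertion to outrun direct alkynylation (which would end in a 2-arylbenzofuran) and 6-endo closure to beat 5-exo closure (aurone): the acetates keep the phenols masked during oxidative addition, the hindered electron-rich arylpalladium species takes up CO readily, and the amine adduct leaves C2 as the only electrophilic carbon. Since both ortho oxygens are equivalent, the one that does not cyclise simply ends as the hydrogen-bonded C5 hydroxyl.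

Step 4
Reactants: 8 acacetin; 9 prenyl bromide (1-bromo-3-methylbut-2-ene)
Product: 10 5-hydroxy-2-(4-methoxyphenyl)-7-[(3-methylbut-2-en-1-yl)oxy]-4H-chromen-4-one
Conditions: 9 (1.1 equiv), K2CO3 (1.5 equiv), acetone, reflux
Reagents that add atoms: none
Why: Williamson etherification should be selective for the 7-hydroxyl, which is the most acidic phenol (conjugated with the pyranone carbonyl), whereas the 5-hydroxyl is held in a hydrogen bond to that carbonyl and does not alkylate with K2CO3.

Step 5
Reactants: 10 5-hydroxy-2-(4-methoxyphenyl)-7-[(3-methylbut-2-en-1-yl)oxy]-4H-chromen-4-one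
Product: 11 5-(methoxymethoxy)-2-(4-methoxyphenyl)-7-[(3-methylbut-2-en-1-yl)oxy]-4H-chromen-4-one
Conditions: NaH (1.5 equiv), MOMCl (1.5 equiv), DMF, 0 °C to rt
Reagents that add atoms: chloromethyl methyl ether, COCCl
Why: Full deprotonation of the chelated 5-hydroxyl with NaH followed by O-alkylation with MOMCl (Williamson-type acetal formation) removes the only acidic proton ahead of the lithiation, and the prenyl ether is inert to these basic conditions.

Step 6
Reactants: 11 5-(methoxymethoxy)-2-(4-methoxyphenyl)-7-[(3-methylbut-2-en-1-yl)oxy]-4H-chromen-4-one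
Product: 14 3-hydroxy-5-(methoxymethoxy)-2-(4-methoxyphenyl)-7-[(3-methylbut-2-en-1-yl)oxy]-4H-chromen-4-one, via 3-lithioflavone 12 (not isolated), via flavone-3-boronate dimethyl ester 13 (not isolated)
Conditions: LiN(iPr)2 (2.0 equiv), THF, −78 °C; B(OMe)3 (3 equiv), −78 to 0 °C; AcOH, 30% aq. H2O2 (2 equiv), 0 °C
Reagents that add atoms: hydrogen peroxide, OO
Why: Deprotonation of the flavone at C3 with LiN(iPr)2 (the vinylic C–H next to the carbonyl), trapping with B(OMe)3 and oxidation of the C–B bond with H2O2 is an established lithiation–borylation–oxidation route from flavones to flavonols, and the prenyl alkene and the aryl ethers should tolerate the amide base at −78 °C and cold, near-stoichiometric peroxide.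

Step 7
Reactants: 14 3-hydroxy-5-(methoxymethoxy)-2-(4-methoxyphenyl)-7-[(3-methylbut-2-en-1-yl)oxy]-4H-chromen-4-one
Product: 15 3,5-dihydroxy-2-(4-methoxyphenyl)-7-[(3-methylbut-2-en-1-yl)oxy]-4H-chromen-4-one (target)
Conditions: HCl (0.2 M), MeOH/THF (1:1), 0 °C to rt
Reagents that add atoms: none
Why: Acid-catalysed acetal methanolysis is especially fast for a methoxymethyl ether peri to the carbonyl, so dilute HCl in methanol should release the hydrogen-bonded 5-hydroxyl well before the aryl prenyl ether ionises.

**Compound list**

1 | phloroglucinol (benzene-1,3,5-triol) | Oc1cc(O)cc(O)c1 | starting material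
2 | 2-iodobenzene-1,3,5-triol | Oc1cc(O)c(I)c(O)c1 | intermediate
3 | 2-iodobenzene-1,3,5-triyl triacetate | CC(=O)Oc1cc(OC(C)=O)c(I)c(OC(C)=O)c1 | intermediate
4 | carbon monoxide | [C-]#[O+] | starting material
5 | 4-ethynylanisole (1-ethynyl-4-methoxybenzene) | C#Cc1ccc(OC)cc1 | starting material
6 | 2-[3-(4-methoxyphenyl)prop-2-ynoyl]benzene-1,3,5-triyl triacetate | COc1ccc(C#CC(=O)c2c(OC(C)=O)cc(OC(C)=O)cc2OC(C)=O)cc1 | intermediate (not isolated)
7 | (2E)-3-(diethylamino)-3-(4-methoxyphenyl)-1-(2,4,6-trihydroxyphenyl)prop-2-en-1-one | CCN(CC)/C(c1ccc(OC)cc1)=C/C(=O)c1c(O)cc(O)cc1O | intermediate (not isolated)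
8 | acacetin, 5,7-dihydroxy-2-(4-methoxyphenyl)-4H-chromen-4-one | COc1ccc(-c2cc(=O)c3c(O)cc(O)cc3o2)cc1 | intermediate
9 | prenyl bromide (1-bromo-3-methylbut-2-ene) | CC(C)=CCBr | starting material
10 | 5-hydroxy-2-(4-methoxyphenyl)-7-[(3-methylbut-2-en-1-yl)oxy]-4H-chromen-4-one | COc1ccc(-c2cc(=O)c3c(O)cc(OCC=C(C)C)cc3o2)cc1 | intermediate
11 | 5-(methoxymethoxy)-2-(4-methoxyphenyl)-7-[(3-methylbut-2-en-1-yl)oxy]-4H-chromen-4-one | COCOc1cc(OCC=C(C)C)cc2oc(-c3ccc(OC)cc3)cc(=O)c12 | intermediate
12 | 3-lithio-5-(methoxymethoxy)-2-(4-methoxyphenyl)-7-[(3-methylbut-2-en-1-yl)oxy]-4H-chromen-4-one | COCOc1cc(OCC=C(C)C)cc2oc(-c3ccc(OC)cc3)c([Li])c(=O)c12 | intermediate (not isolated)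
13 | dimethyl {5-(methoxymethoxy)-2-(4-methoxyphenyl)-7-[(3-methylbut-2-en-1-yl)oxy]-4-oxo-4H-chromen-3-yl}boronate | COCOc1cc(OCC=C(C)C)cc2oc(-c3ccc(OC)cc3)c(B(OC)OC)c(=O)c12 | intermediate (not isolated)
14 | 3-hydroxy-5-(methoxymethoxy)-2-(4-methoxyphenyl)-7-[(3-methylbut-2-en-1-yl)oxy]-4H-chromen-4-one | COCOc1cc(OCC=C(C)C)cc2oc(-c3ccc(OC)cc3)c(O)c(=O)c12 | intermediate
15 | 3,5-dihydroxy-2-(4-methoxyphenyl)-7-[(3-methylbut-2-en-1-yl)oxy]-4H-chromen-4-one | COc1ccc(-c2oc3cc(OCC=C(C)C)cc(O)c3c(=O)c2O)cc1 | target

**Step count**

Total steps: 7. Longest linear sequence: 7 steps, from phloroglucinol 1.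

**Steps most likely to fail, with fallbacks**

Step 3. Three things may go wrong. CO insertion may lose out to direct alkynylation followed by closure to a benzofuran. The aroylpalladium intermediate may be captured by diethylamine as an amide. Oxidative addition into the doubly ortho-substituted iodide may be slow enough that iodine is lost once the acetates have been cleaved. In that case acacetin would be made without palladium. Phloroglucinol 1 and commercial ethyl 3-(4-methoxyphenyl)-3-oxopropanoate are heated neat at about 240 °C (Mentzer-type thermal condensation of a phenol with a beta-keto ester), which should give the 5,7-dihydroxyflavone directly with loss of ethanol and water. This fallback sets out from 1 and rejoins the route at 8; it makes no new compound.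

Step 6. Deprotonation at C3 may be incomplete or misdirected (attack of the amide base at C2 or at the allylic ether methylene), or the prenyl alkene may be epoxidised by peracid formed from AcOH and H2O2 during the boronate oxidation. The fallback installs the C3 oxygen before the prenyl group and sets out from acacetin 8. Double methoxymethylation (NaH, MOMCl, DMF) should give 5,7-bis(methoxymethoxy)-2-(4-methoxyphenyl)-4H-chromen-4-one F1. Dimethyldioxirane in acetone/CH2Cl2 at 0 °C then epoxidises the C2–C3 bond to racemic cis-fused 2,3-epoxy-5,7-bis(methoxymethoxy)-2-(4-methoxyphenyl)chroman-4-one F2. HCl in MeOH at 40–50 °C opens the epoxide at C2, lets the product tautomerise to the flavonol and removes both acetals, giving kaempferide F3. Alkylation with prenyl bromide 9 (1.0 equiv) and K2CO3 (1.0 equiv) in acetone at rt should then take place at the most acidic 7-hydroxyl, and the fallback rejoins the route at target 15.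

Step 7. The acid-labile prenyl ether may ionise to the prenyl cation in competition with acetal hydrolysis. The fallback replaces the acetal with a fluoride-labile group and sets out from 10. Silylation of the chelated hydroxyl (TBSOTf, 2,6-lutidine, CH2Cl2) should give 5-[(tert-butyldimethylsilyl)oxy]-2-(4-methoxyphenyl)-7-[(3-methylbut-2-en-1-yl)oxy]-4H-chromen-4-one F4. The same LiN(iPr)2 / B(OMe)3 / H2O2 sequence, through the 3-lithio derivative F5 and the flavone-3-boronate dimethyl ester F6, should give the 3-hydroxy silyl ether F7. Bu4NF buffered with AcOH in THF at 0 °C then removes the silyl group without acid, and the fallback rejoins the route at target 15.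

Further compounds
F0 | step 3 | none | none
F1 | step 6 | 5,7-bis(methoxymethoxy)-2-(4-methoxyphenyl)-4H-chromen-4-one | COCOc1cc(OCOC)cc2oc(-c3ccc(OC)cc3)cc(=O)c12
F2 | step 6 | racemic cis-fused 2,3-epoxy-5,7-bis(methoxymethoxy)-2-(4-methoxyphenyl)chroman-4-one (one enantiomer drawn) | COc1ccc(cc1)[C@@]12O[C@@H]1C(=O)c1c(OCOC)cc(OCOC)cc1O2
F3 | step 6 | kaempferide, 3,5,7-trihydroxy-2-(4-methoxyphenyl)-4H-chromen-4-one | COc1ccc(-c2oc3cc(O)cc(O)c3c(=O)c2O)cc1
F4 | step 7 | 5-[(tert-butyldimethylsilyl)oxy]-2-(4-methoxyphenyl)-7-[(3-methylbut-2-en-1-yl)oxy]-4H-chromen-4-one | CC(C)(C)[Si](C)(C)Oc1cc(OCC=C(C)C)cc2oc(-c3ccc(OC)cc3)cc(=O)c12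
F5 | step 7 | 3-lithio-5-[(tert-butyldimethylsilyl)oxy]-2-(4-methoxyphenyl)-7-[(3-methylbut-2-en-1-yl)oxy]-4H-chromen-4-one | CC(C)(C)[Si](C)(C)Oc1cc(OCC=C(C)C)cc2oc(-c3ccc(OC)cc3)c([Li])c(=O)c12
F6 | step 7 | dimethyl {5-[(tert-butyldimethylsilyl)oxy]-2-(4-methoxyphenyl)-7-[(3-methylbut-2-en-1-yl)oxy]-4-oxo-4H-chromen-3-yl}boronate | CC(C)(C)[Si](C)(C)Oc1cc(OCC=C(C)C)cc2oc(-c3ccc(OC)cc3)c(B(OC)OC)c(=O)c12
F7 | step 7 | 5-[(tert-butyldimethylsilyl)oxy]-3-hydroxy-2-(4-methoxyphenyl)-7-[(3-methylbut-2-en-1-yl)oxy]-4H-chromen-4-one | CC(C)(C)[Si](C)(C)Oc1cc(OCC=C(C)C)cc2oc(-c3ccc(OC)cc3)c(O)c(=O)c12
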